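**Strategy.** Target numbering: bicyclo[3.2.1]octa-2,6-dien-8-one, C1 = acetoxy bridgehead, C7 = octenyl-bearing alkene carbon. The α-acetoxy ketone C1(OAc)–C8(=O) is a masked α-ketol, so the five-membered ring C1–C7=C6–C5–C8 is closed last by a strain-driven α-ketol shift. In a cis-fused 1-hydroxybicyclo[4.2.0]octa-3,7-dien-2-one the cyclobutene carbon migrates from the carbinol to the enone carbonyl, giving the bridged ketone and the bridgehead alkoxide, which is acetylated in the same flask. The precursor comes from an enone–alkyne [2+2] photocycloaddition steered by a temporary silicon tether; one asymmetric allylboration sets both side-chain stereocentres.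

Key step: step 13

Assumption: (−)-Ipc2BH is taken to hydroborate cyclohexa-1,3-diene in the same sense as simple cis-alkenes, giving the (S)-configured allylic C–B centre; if the sense is opposite, the reagent from (−)-α-pinene is used and nothing else changes.

Numbering of the bicyclo[4.2.0] intermediates: C1 ring fusion (α to C2), C2 carbonyl, C3, C4, C5 (side chain), C6 ring fusion, C7, C8 (octenyl-bearing).

Step 1
Reactants: 1 (Z)-oct-2-en-1-ol
Product: 2 (Z)-1-bromooct-2-ene
Conditions: CBr4, PPh3, CH2Cl2, 0 °C
Reagents that add atoms: carbon tetrabromide, BrC(Br)(Br)Br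
Why: Appel bromination of a primary allylic alcohol proceeds by SN2 at CH2, which at 0 °C should keep the Z-alkene and avoid allylic transposition.

Step 2
Reactants: 2 (Z)-1-bromooct-2-ene; 3 ethynylmagnesium bromide
Product: 4 (Z)-undec-4-en-1-yne
Conditions: 3 (3 equiv), CuBr·SMe2 (5 mol %), THF, 0 °C → rt
Reagents that add atoms: none
Why: Copper-catalysed alkynyl–allyl coupling at the primary allylic bromide is the standard entry to skipped enynes and should retain the Z geometry.

Step 3
Reactants: 4 (Z)-undec-4-en-1-yne; 5 dichlorodiisopropylsilane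
Product: 7 chloro(diisopropyl)[(4Z)-undec-4-en-1-yn-1-yl]silane, via lithium acetylide 6 (not isolated)
Conditions: n-BuLi, THF, −78 °C; cannulated into 5 (3 equiv), THF, −78 → 0 °C; excess 5 removed in vacuo, used crude
Reagents that add atoms: none
Why: Low-temperature lithiation of the terminal alkyne followed by mono-substitution at silicon of excess dichlorosilane should give the alkynylchlorosilane without propargyl–allenyl isomerisation of the skipped enyne.

Step 4
Reactants: 8 (+)-α-pinene
Product: 9 (−)-diisopinocampheylborane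
Conditions: BH3·SMe2, THF, 0 °C; 15 % excess 8, 0 °C, 3 d (crystallisation)
Reagents that add atoms: borane–dimethyl sulfide, [BH3-][S+](C)C
Why: Double hydroboration of α-pinene occurs anti to the gem-dimethyl bridge, and equilibration with excess pinene during crystallisation should upgrade the reagent to high enantiopurity.

Step 5
Reactants: 9 (−)-diisopinocampheylborane; 10 cyclohexa-1,3-diene; 11 methyl 4-oxobutanoate
Product: 14 methyl (4R)-4-[(1R)-cyclohex-2-en-1-yl]-4-hydroxybutanoate, via allylborane 12 (not isolated), via borinate 13 (not isolated)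
Conditions: 9 + 10, THF, −25 °C, 12 h; 11, Et2O, −78 °C, 3 h; ethanolamine, rt, filtration; used crude
Reagents that add atoms: none
Why: Asymmetric hydroboration gives the cyclohex-2-enylborane, which adds to the aldehyde through a chair Zimmerman–Traxler transition state (Brown allylboration), so the ring-locked Z geometry gives the syn diastereomer while the C–B centre, transferred syn-SE2′, fixes the ring carbon as R and hence the carbinol as R.

Step 6
Reactants: 14 methyl (4R)-4-[(1R)-cyclohex-2-en-1-yl]-4-hydroxybutanoate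
Product: 15 methyl (4R)-4-[(1R)-cyclohex-2-en-1-yl]-4-(triethylsilyloxy)butanoate
Conditions: TESCl, imidazole, CH2Cl2, 0 °C
Reagents that add atoms: chlorotriethylsilane, CC[Si](Cl)(CC)CC
Why: Silylation of the secondary alcohol is faster than γ-lactonisation and masks the carbinol for the oxidation that follows.

Step 7
Reactants: 15 methyl (4R)-4-[(1R)-cyclohex-2-en-1-yl]-4-(triethylsilyloxy)butanoate
Product: 16 methyl (4R)-4-[(1R)-4-oxocyclohex-2-en-1-yl]-4-(triethylsilyloxy)butanoate
Conditions: Rh2(cap)4 (1 mol %), t-BuOOH (70 % aq., 5 equiv), K2CO3, CH2Cl2, rt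
Reagents that add atoms: tert-butyl hydroperoxide, CC(C)(C)OO
Why: Radical allylic oxidation should abstract hydrogen from the unhindered ring CH2 and oxygenate the allyl radical at the terminus remote from the branched substituent, giving the 4-substituted cyclohex-2-enone without touching the ring stereocentre.

Step 8
Reactants: 16 methyl (4R)-4-[(1R)-4-oxocyclohex-2-en-1-yl]-4-(triethylsilyloxy)butanoate; 7 chloro(diisopropyl)[(4Z)-undec-4-en-1-yn-1-yl]silane
Product: 18 alkynylsilyl-tethered enone, via hydroxy enone 17 (not isolated)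
Conditions: HF·pyridine, pyridine, THF, 0 °C; NaHCO3 work-up; crude 17, 7, imidazole, CH2Cl2, 0 °C → rt
Reagents that add atoms: none
Why: Buffered fluoride removes the TES group without base or strong acid, and immediate silylation of the crude γ-hydroxy ester with the alkynylchlorosilane installs the temporary tether before lactonisation can compete.

Step 9
Reactants: 18 alkynylsilyl-tethered enone
Product: 19 tethered cyclobutene photoadduct
Conditions: hν (350–366 nm, uranium-glass filter), degassed CH2Cl2, 5 mM, 0 °C, stopped at about 90 % conversion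
Reagents that add atoms: none
Why: In this intramolecular enone–alkyne [2+2] photocycloaddition the three-atom C–O–Si linker lets the silicon-bearing alkyne carbon reach only the β-carbon on the face that carries the side chain, so the tether should set both the regiochemistry (chain-bearing carbon to Cα) and the cis relation of cyclobutene and side chain at C6, while the C1–H centre is rehybridised later.

Step 10
Reactants: 19 tethered cyclobutene photoadduct
Product: 21 tethered bicyclo[4.2.0]octa-3,7-dien-2-one, via silyl enol ether 20 (not isolated)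
Conditions: LDA, TMSCl, THF, −78 °C; Pd(OAc)2 (1.1 equiv), MeCN, rt
Reagents that add atoms: none
Why: Kinetic enolisation at the C3 methylene (the ring-fusion C1–H is tertiary and hindered) followed by Saegusa–Ito oxidation should introduce the C3=C4 double bond.

Step 11
Reactants: 21 tethered bicyclo[4.2.0]octa-3,7-dien-2-one
Product: 23 acetoxy dienone, via hydroxy ester 22 (not isolated)
Conditions: TBAF/AcOH (1:1, 4 equiv), THF–DMF, 0 °C → rt; Ac2O, pyridine, DMAP (cat.), 0 °C, same flask
Reagents that add atoms: acetic anhydride, CC(=O)OC(C)=O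
Why: Fluoride cleaves the Si–O bond and then protodesilylates the fluoride-activated cyclobutenylsilane (C–Si to C–H), while acetic-acid buffering and immediate acetylation should outrun γ-lactonisation of the liberated hydroxy ester.

Step 12
Reactants: 23 acetoxy dienone
Product: 25 cyclobutene α-ketol, via potassium dienolate 24 (not isolated)
Conditions: KHMDS (1.1 equiv), THF, −78 °C; 2-(phenylsulfonyl)-3-phenyloxaziridine, −78 °C; AcOH, −78 °C
Reagents that add atoms: 2-(phenylsulfonyl)-3-phenyloxaziridine, O=S(=O)(c1ccccc1)N1OC1c1ccccc1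
Why: The ring-fusion C1–H is the only α-hydrogen of the enone, so kinetic α′-deprotonation and Davis hydroxylation should place oxygen on C1 on the face of the former hydrogen, because a trans-fused cyclobutene is prohibitively strained, and the cold acidic quench prevents premature rearrangement.

Step 13
Reactants: 25 cyclobutene α-ketol
Product: 28 clavubicyclone, via cyclobutenyl alkoxide 26 (not isolated), via bridgehead alkoxide 27 (not isolated)
Conditions: KHMDS (1.05 equiv), THF, −78 → −30 °C; Ac2O (3 equiv), −30 → 0 °C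
Reagents that add atoms: acetic anhydride, CC(=O)OC(C)=O
Why: Deprotonation gives the tertiary alkoxide 26, whose exocyclic cyclobutene bond C1–C8 lies nearly perpendicular to the plane of the adjacent enone carbonyl, so C8 migrates suprafacially to C2 in an α-ketol (acyloin) shift, the carbinol carbon becomes the bridging ketone and the former carbonyl oxygen becomes the bridgehead alkoxide 27, which Ac2O traps. The closest known reaction type is the ring-expanding α-ketol rearrangement of 1-acylcyclobutanols to 2-hydroxycyclopentanones, and the same 1,2-alkenyl shift in bicyclo[4.2.0]oct-7-en-2-ones is the first event of the Cargill rearrangement. One ring is closed, the five-membered ring C1–C7=C6–C5–C8 of the target, by one-carbon ring expansion of the cyclobutene (the migrating carbon adds 3-exo-trig to the carbonyl in a bridged transition state as its old bond breaks), and the cycloheptadiene perimeter appears at the same moment. The only new stereocentre, the bridgehead C1 of the target, is fixed by suprafacial migration across the face on which the cyclobutene is already fused, so the two-carbon bridge ends cis to the side chain (side chain endo) and C4 and C5 are carried over unchanged. The step needs migration of the cyclobutene carbon rather than the ring carbon C6 (which would give a bicyclo[3.3.0]octadienone) and needs the sequence to stop before a second ketol shift. The C1–C6 bond lies close to the carbonyl plane and cannot overlap with π*, only the desired shift releases the cyclobutene strain, and cold in-flask acetylation removes the alkoxide that a second shift would require.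

**Compound list**

1 | (Z)-oct-2-en-1-ol | CCCCC/C=C\CO | starting material
2 | (Z)-1-bromooct-2-ene | CCCCC/C=C\CBr | intermediate
3 | ethynylmagnesium bromide | C#C[Mg]Br | starting material
4 | (Z)-undec-4-en-1-yne | CCCCC/C=C\CC#C | intermediate
5 | dichlorodiisopropylsilane | CC(C)[Si](Cl)(Cl)C(C)C | starting material
6 | lithium (Z)-undec-4-en-1-yn-1-ide (not isolated) | CCCCC/C=C\CC#C[Li] | intermediate
7 | chloro(diisopropyl)[(4Z)-undec-4-en-1-yn-1-yl]silane | CCCCC/C=C\CC#C[Si](Cl)(C(C)C)C(C)C | intermediate
8 | (+)-α-pinene, (1R,5R) | CC1=CC[C@@H]2C[C@H]1C2(C)C | starting material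
9 | (−)-diisopinocampheylborane, from (+)-α-pinene | B([C@@H]1C[C@@H]2C[C@H]([C@H]1C)C2(C)C)[C@@H]1C[C@@H]2C[C@H]([C@H]1C)C2(C)C | intermediate
10 | cyclohexa-1,3-diene | C1=CC=CCC1 | starting material
11 | methyl 4-oxobutanoate | COC(=O)CCC=O | starting material
12 | B-[(1S)-cyclohex-2-en-1-yl]diisopinocampheylborane (not isolated) | B([C@@H]1C=CCCC1)([C@@H]1C[C@@H]2C[C@H]([C@H]1C)C2(C)C)[C@@H]1C[C@@H]2C[C@H]([C@H]1C)C2(C)C | intermediate
13 | diisopinocampheylborinate ester of 14 (not isolated) | COC(=O)CC[C@@H](OB([C@@H]1C[C@@H]2C[C@H]([C@H]1C)C2(C)C)[C@@H]1C[C@@H]2C[C@H]([C@H]1C)C2(C)C)[C@H]1C=CCCC1 | intermediate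
14 | methyl (4R)-4-[(1R)-cyclohex-2-en-1-yl]-4-hydroxybutanoate | COC(=O)CC[C@@H](O)[C@H]1C=CCCC1 | intermediate
15 | methyl (4R)-4-[(1R)-cyclohex-2-en-1-yl]-4-(triethylsilyloxy)butanoate | COC(=O)CC[C@@H](O[Si](CC)(CC)CC)[C@H]1C=CCCC1 | intermediate
16 | methyl (4R)-4-[(1R)-4-oxocyclohex-2-en-1-yl]-4-(triethylsilyloxy)butanoate | COC(=O)CC[C@@H](O[Si](CC)(CC)CC)[C@H]1C=CC(=O)CC1 | intermediate
17 | methyl (4R)-4-hydroxy-4-[(1R)-4-oxocyclohex-2-en-1-yl]butanoate (not isolated) | COC(=O)CC[C@@H](O)[C@H]1C=CC(=O)CC1 | intermediate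
18 | methyl (4R)-4-{[diisopropyl((4Z)-undec-4-en-1-yn-1-yl)silyl]oxy}-4-[(1R)-4-oxocyclohex-2-en-1-yl]butanoate | COC(=O)CC[C@@H](O[Si](C(C)C)(C(C)C)C#CC/C=C\CCCCC)[C@H]1C=CC(=O)CC1 | intermediate
19 | tethered photoadduct: cis-fused bicyclo[4.2.0]oct-7-en-2-one with the (2Z)-oct-2-enyl group on C8; the side-chain oxygen and C7 are joined through Si(iPr)2 in a six-membered oxasilane ring; cyclobutene and side chain on one face, H1, H5 and H6 on the other | CCCCC/C=C\CC1=C3[C@H]2[C@@H]1C(=O)CC[C@H]2[C@@H](CCC(=O)OC)O[Si]3(C(C)C)C(C)C | intermediate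
20 | 2-trimethylsilyloxy-2-ene (silyl enol ether) of 19 (not isolated) | CCCCC/C=C\CC1=C3[C@H]2[C@@H]1C(O[Si](C)(C)C)=CC[C@H]2[C@@H](CCC(=O)OC)O[Si]3(C(C)C)C(C)C | intermediate
21 | tethered bicyclo[4.2.0]octa-3,7-dien-2-one (19 with a C3=C4 double bond) | CCCCC/C=C\CC1=C3[C@H]2[C@@H]1C(=O)C=C[C@H]2[C@@H](CCC(=O)OC)O[Si]3(C(C)C)C(C)C | intermediate
22 | methyl (4R)-4-hydroxy-4-[(1S,5R,6R)-8-[(2Z)-oct-2-en-1-yl]-2-oxobicyclo[4.2.0]octa-3,7-dien-5-yl]butanoate (not isolated) | CCCCC/C=C\CC1=C[C@H]2[C@@H]1C(=O)C=C[C@H]2[C@@H](CCC(=O)OC)O | intermediate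
23 | methyl (4R)-4-acetoxy-4-[(1S,5R,6R)-8-[(2Z)-oct-2-en-1-yl]-2-oxobicyclo[4.2.0]octa-3,7-dien-5-yl]butanoate | CCCCC/C=C\CC1=C[C@H]2[C@@H]1C(=O)C=C[C@H]2[C@@H](CCC(=O)OC)OC(C)=O | intermediate
24 | potassium C1=C2 dienolate of 23 (not isolated) | CCCCC/C=C\CC1=C[C@H]2C1=C([O-])C=C[C@H]2[C@@H](CCC(=O)OC)OC(C)=O.[K+] | intermediate
25 | methyl (4R)-4-acetoxy-4-[(1R,5R,6R)-1-hydroxy-8-[(2Z)-oct-2-en-1-yl]-2-oxobicyclo[4.2.0]octa-3,7-dien-5-yl]butanoate | CCCCC/C=C\CC1=C[C@H]2[C@]1(O)C(=O)C=C[C@H]2[C@@H](CCC(=O)OC)OC(C)=O | intermediate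
26 | potassium alkoxide of 25 (not isolated) | CCCCC/C=C\CC1=C[C@H]2[C@]1([O-])C(=O)C=C[C@H]2[C@@H](CCC(=O)OC)OC(C)=O.[K+] | intermediate
27 | potassium bridgehead alkoxide, bicyclo[3.2.1]octa-2,6-dien-8-one skeleton (not isolated) | CCCCC/C=C\CC1=C[C@H]2C(=O)[C@]1([O-])C=C[C@H]2[C@@H](CCC(=O)OC)OC(C)=O.[K+] | intermediate
28 | clavubicyclone, methyl (4R)-4-acetoxy-4-[(1S,4R,5R)-1-acetoxy-7-[(2Z)-oct-2-en-1-yl]-8-oxobicyclo[3.2.1]octa-2,6-dien-4-yl]butanoate | CCCCC/C=C\CC1=C[C@H]2C(=O)[C@]1(OC(C)=O)C=C[C@H]2[C@@H](CCC(=O)OC)OC(C)=O | target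

**Totals.** Total step count: 13. Longest linear sequence: 10 steps (steps 4–13); the chlorosilane branch (steps 1–3) joins at step 8.

**Steps most likely to fail**

1. Step 13. The bridgehead alkoxide may undergo a second ketol shift (migration of the C2 vinyl carbon to C8, contracting to the conjugated bicyclo[3.3.0] ketol) before it is acetylated, or acetyl transfer may compete with the first shift. Fallback, from 25 back to 28: the rearrangement is run under chelation control instead of as a free alkoxide. Et2AlCl (1.1 equiv) in CH2Cl2 at −78 → −20 °C forms the five-membered aluminium ketolate, in which only the cyclobutene bond is aligned with the carbonyl π*. Rochelle-salt work-up should give the free bridgehead ketol methyl (4R)-4-acetoxy-4-[(1S,4R,5R)-1-hydroxy-7-[(2Z)-oct-2-en-1-yl]-8-oxobicyclo[3.2.1]octa-2,6-dien-4-yl]butanoate F1, which is isolated and acetylated separately (Ac2O, DMAP, Et3N, CH2Cl2, 0 °C) to 28.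

2. Step 9. The excited enone may isomerise the skipped Z-alkene or abstract hydrogen from its doubly activated CH2, and over-irradiation may trigger a 1,3-acyl shift of the β,γ-unsaturated ketone product. Fallback, from 17 back to 19: the Z-octenyl chain is attached after the photochemical step. Crude 17 is silylated with chloro(3-chloroprop-1-yn-1-yl)diisopropylsilane F2 (from propargyl chloride, n-BuLi and 5) to give the chloropropynylsilyl-tethered enone F3. Irradiation as in step 9 should give the 8-chloromethyl cyclobutene photoadduct F4. Its allylic chloride is then coupled at CH2 with (Z)-hept-1-enylcopper, made by Normant carbocupration of acetylene with n-pentylmagnesium bromide and CuBr·SMe2 (THF, −40 °C), which sets the Z-alkene and gives 19.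

3. Step 11. The liberated γ-hydroxy ester may lactonise before it is acetylated, and C–Si cleavage at the hindered diisopropylsilyl group may be sluggish. Fallback, from 21 back to 23: the Si–O bond is opened by acetolysis, so that no free hydroxyl is formed. Ac2O with Bi(OTf)3 (cat.) in MeCN at 0 °C should convert the silyl ether directly into the secondary acetate and leave an acetoxysilane on C7, the acetate–acetoxysilane F5. TBAF/AcOH in THF then protodesilylates the activated cyclobutenyl acetoxysilane to give 23.

**Further compounds**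

F1 | step 13 | methyl (4R)-4-acetoxy-4-[(1S,4R,5R)-1-hydroxy-7-[(2Z)-oct-2-en-1-yl]-8-oxobicyclo[3.2.1]octa-2,6-dien-4-yl]butanoate | CCCCC/C=C\CC1=C[C@H]2C(=O)[C@]1(O)C=C[C@H]2[C@@H](CCC(=O)OC)OC(C)=O
F2 | step 9 | chloro(3-chloroprop-1-yn-1-yl)diisopropylsilane | ClCC#C[Si](Cl)(C(C)C)C(C)C
F3 | step 9 | methyl (4R)-4-{[(3-chloroprop-1-yn-1-yl)diisopropylsilyl]oxy}-4-[(1R)-4-oxocyclohex-2-en-1-yl]butanoate | COC(=O)CC[C@@H](O[Si](C(C)C)(C(C)C)C#CCCl)[C@H]1C=CC(=O)CC1
F4 | step 9 | tethered photoadduct as 19 with chloromethyl in place of the oct-2-enyl group on C8 | ClCC1=C3[C@H]2[C@@H]1C(=O)CC[C@H]2[C@@H](CCC(=O)OC)O[Si]3(C(C)C)C(C)C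
F5 | step 11 | methyl (4R)-4-acetoxy-4-[(1S,5R,6R)-7-[acetoxy(diisopropyl)silyl]-8-[(2Z)-oct-2-en-1-yl]-2-oxobicyclo[4.2.0]octa-3,7-dien-5-yl]butanoate | CCCCC/C=C\CC1=C([Si](OC(C)=O)(C(C)C)C(C)C)[C@H]2[C@@H]1C(=O)C=C[C@H]2[C@@H](CCC(=O)OC)OC(C)=O
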